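The next flask is either charged with more catalyst or given more gas, and the choice hangs on what catalyst has returned so far.

all flasks: gas phase 83 mM (held)
- Wednesday's: starting material 1.5 M; protic impurity 0.030 M; catalyst 3.8 mM; run made earlier
- Tuesday's: starting material 1.5 M; protic impurity 0.030 M; catalyst 5.6 mM; run made earlier
- Thursday's: starting material 3 M; protic impurity 0.030 M; catalyst 7.5 mM; run made earlier
- flask: starting material 1.5 M; protic impurity 0.0300 M; catalyst 7.5 mM; time 12 min

- Wednesday's (time / min: target / %, starting material / %): 1.00: 0.3, 97.6; 3.00: 2.1, 94.9; 6.00: 4.7, 92.2; 8.00: 5.3, 91.1; 12.0: 9.6, 90.0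
- Tuesday's (time / min: target / %, starting material / %): 2.50: 2.3, 96.9; 5.00: 4.1, 92.2; 8.00: 8.4, 87.6; 10.0: 10.8, 87.9; 12.0: 12.2, 84.9
- Thursday's (time / min: target / %, starting material / %): 1.00: 1.1, 98.1; 3.00: 3.1, 95.2; 6.00: 8.2, 90.9; 8.00: 11.5, 88.2; 12.0: 13.8, 84.6

(standard deviation of a reading: 1 percentage point)

- how much target there is at 12 min, in percent of the starting material charged
- the change that raises the amount of target at 12 min, in percent of the starting material charged most ("none" if none brings more than 2 percentage points) (oak / ash / birch / none)
- amount of target at 12 min, in percent of the starting material charged, after oak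

- oak: doubling the amount of catalyst, all else as stated
- ash: doubling the transfer coefficient of the gas phase, all else as stated
- birch: doubling the saturation concentration of gas phase, all else as stated

- at the start none of the gas phase is in solution

Call the **scaled rate** (a specific activity) the fraction of the charge turned into target per minute over a run, multiplied by Thursday's catalyst over the run's own catalyst; Thursday's reading is 0.0115 min⁻¹. Call the **load** the charge of starting material times the charge of catalyst, relative to Thursday's.

| Run | Load | Scaled rate |
|---|---|---|
| Wednesday's | 0.253 | 0.0158 min⁻¹ |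
| Tuesday's | 0.373 | 0.0136 min⁻¹ |
| Thursday's | 1.00 | 0.0115 min⁻¹ |

These readings show the scaled rate falling as load rises: Wednesday's stands above Tuesday's, and Tuesday's above Thursday's. The flask's load is 0.500, so the reckoning made here interpolates a scaled rate of 0.0132 min⁻¹ and expects 15.8%. Oak brings the load to 1.00, matching Thursday's, so Thursday's scaled rate applies and gives 27.6%, a gain of 12 percentage points. Every run held the gas at 83 mM, so no reading prices ash or birch. This reckoning therefore charges more catalyst and chooses oak.

The forecast gives 14.2% (12.7% to 16.5%), chooses birch, and puts oak at 20% (17% to 24.5%), which is lower than the reckoning here. Of the gas order behind its choice it says: “That order is assumed, since no run varied the gas”.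

The flask gives 15.2%. The best change is oak, worth 10 points, against 7.6 points for birch and 1.3 points for ash, and oak ends at 25.6%.

    starting material + protic impurity → quenched substrate (k = 0.0350 M⁻¹ s⁻¹)
    starting material + dissolved gas → uncatalysed product (k = 3.20 × 10⁻⁴ M⁻¹ s⁻¹)
    dissolved gas + catalyst ⇌ idle complex, settled at all times (K = 6.40 M⁻¹)
    starting material + dissolved gas + catalyst → catalyst + target (k = 0.700 M⁻² s⁻¹)
    gas phase ⇌ dissolved gas, rate k5*(csat - [dissolved gas]) (kL = 0.0230 s⁻¹)

The flask's own scaled rate is 0.0127 min⁻¹, and after oak it is 0.0107 min⁻¹, lower. A neighbouring flask has the same charges and is read later, at 20 min. The flask's scaled rate carried to that time gives 25.4%. That neighbouring flask holds 24.4% target, with 71% of the starting material left.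

The numbers in the tables come from a simulation on assumed constants; noise was put on by code.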